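**Plan**
1. Locants and enabling feature: each oxolane is O1, C2 (aryl), C3 (bearing C9H2OH), C4 (bearing OH and C7'H2–aryl), C5. Unit A has ring a on C7' and ring b on C2, unit B has ring c on C7' and ring d on C2, and rings b and c form the biaryl. C4 is bonded directly to C5 in both rings, so a C5 lactone carbonyl turns each tertiary carbinol carbon into an enolate carbon that can receive its oxygen last.
2. Cuts, in retrosynthetic order: both C5H2 back to C5=O; both C4–O bonds; the ring b–ring c aryl–aryl bond; both C4–C7' bonds; in each lactone C2–C3 and O1–C5, back to an aryl aldehyde and a succinyl imide.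
3. Forward order: each lactone ring is made separately (a succinate aldol forms C2–C3, the aldolate closes O1–C5); C9 is reduced and silylated and C4 is benzylated; the two lactones are joined by Suzuki coupling; both C4–O bonds are made together; both C5 carbonyls are reduced to CH2; deprotection follows.
4. Stereochemistry: C2 and C3 of both units come from syn aldol reactions controlled by (S)-4-benzyloxazolidin-2-one (2,3-trans lactones). C4 of both units comes from oxygen transfer to the enolate face anti to the C3 substituent.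
5. Naming: lactone names use oxolan-2-one locants (C2 = target C5, C3 = target C4, C4 = target C3, C5 = target C2); the Why lines use target locants.

Key step: step 18

Remark: the b–c biaryl axis has only two ortho substituents (the two oxygens) and is assumed to rotate freely, so no atropisomers are considered; lactol 32 is carried as its anomeric mixture.

**Route**

Step 1
Reactants: 1 (S)-4-benzyloxazolidin-2-one; 2 methyl 4-chloro-4-oxobutanoate
Product: 3 (S)-4-benzyl-3-(4-methoxy-4-oxobutanoyl)oxazolidin-2-one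
Conditions: n-BuLi, THF, −78 °C; then 2, −78 to 0 °C
Reagents that add atoms: none
Why: N-acylation of the lithiated oxazolidinone by an acid chloride is the standard entry to Evans imides, and the distal methyl ester is not attacked at −78 °C.

Step 2
Reactants: 4 5-bromovanillin
Product: 5 4-(benzyloxy)-3-bromo-5-methoxybenzaldehyde
Conditions: BnBr, K2CO3, DMF, rt
Reagents that add atoms: benzyl bromide, BrCc1ccccc1
Why: Williamson etherification of the acidic phenol gives a benzyl ether that should survive the enolate, borane, palladium and hydride steps until the final hydrogenolysis.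

Step 3
Reactants: 3 (S)-4-benzyl-3-(4-methoxy-4-oxobutanoyl)oxazolidin-2-one; 5 4-(benzyloxy)-3-bromo-5-methoxybenzaldehyde
Product: 8 (S)-4-benzyl-3-{[(2S,3S)-2-(4-benzyloxy-3-bromo-5-methoxyphenyl)-5-oxooxolan-3-yl]carbonyl}oxazolidin-2-one (trans lactone imide A), via boron enolate 6 (not isolated), via boron aldolate 7 (not isolated)
Conditions: Bu2BOTf, i-Pr2NEt, CH2Cl2, −78 to 0 °C; 5, −78 to 0 °C; pH 7 buffer, MeOH, 30% H2O2, 0 °C to rt
Reagents that add atoms: none
Why: Evans syn aldol reaction, in which soft enolisation gives the Z-boron enolate at the imide α-carbon only, the Zimmerman–Traxler chair with the auxiliary benzyl group blocking one face sets C3 (S) and C2 (S) (descriptors as in 8) as the syn aldolate, and the aldolate oxygen then closes onto the γ-methyl ester (5-exo-trig lactonisation) so that syn becomes the 2,3-trans lactone.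

Step 4
Reactants: 8 trans lactone imide A
Product: 10 (2S,3S)-2-(4-benzyloxy-3-bromo-5-methoxyphenyl)-5-oxooxolane-3-carboxylic acid, via peroxy acid 9 (not isolated)
Conditions: LiOH, 30% H2O2, THF/H2O, 0 °C; Na2SO3; HCl to pH 2
Reagents that add atoms: hydrogen peroxide (as LiOOH), OO
Why: Hydroperoxide cleavage of the N-acyl oxazolidinone attacks the exocyclic imide carbonyl without epimerising C3, sulfite reduces the peroxy acid, and acidification re-closes any lactone opened by hydroxide.

Step 5
Reactants: 10 (2S,3S)-2-(4-benzyloxy-3-bromo-5-methoxyphenyl)-5-oxooxolane-3-carboxylic acid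
Product: 11 (4R,5S)-5-(4-benzyloxy-3-bromo-5-methoxyphenyl)-4-(hydroxymethyl)oxolan-2-one
Conditions: BH3·SMe2, THF, 0 °C to rt; MeOH
Reagents that add atoms: none
Why: Borane reduces a carboxylic acid through its acyloxyborane much faster than a lactone, and the non-basic medium should keep the new C9 hydroxyl from translactonising onto C5.

Step 6
Reactants: 11 (4R,5S)-5-(4-benzyloxy-3-bromo-5-methoxyphenyl)-4-(hydroxymethyl)oxolan-2-one
Product: 12 (4R,5S)-5-(4-benzyloxy-3-bromo-5-methoxyphenyl)-4-[(tert-butyldimethylsilyloxy)methyl]oxolan-2-one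
Conditions: TBSCl, imidazole, DMF, 0 °C to rt
Reagents that add atoms: tert-butyldimethylsilyl chloride, CC(C)(C)[Si](C)(C)Cl
Why: Imidazole-mediated silylation masks the only free hydroxyl before enolate chemistry and makes the C3 substituent bulky enough to direct both the alkylation and the later oxygenation.

Step 7
Reactants: 13 (4-benzyloxy-3-methoxyphenyl)methanol
Product: 14 1-(benzyloxy)-4-(bromomethyl)-2-methoxybenzene
Conditions: PBr3, CH2Cl2, 0 °C
Reagents that add atoms: phosphorus tribromide, BrP(Br)Br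
Why: Bromination of an electron-rich benzylic alcohol with PBr3 is routine, and the bromide is to be used at once.

Step 8
Reactants: 12 (4R,5S)-5-(4-benzyloxy-3-bromo-5-methoxyphenyl)-4-[(tert-butyldimethylsilyloxy)methyl]oxolan-2-one; 14 1-(benzyloxy)-4-(bromomethyl)-2-methoxybenzene
Product: 16 (3S,4R,5S)-3-(4-benzyloxy-3-methoxybenzyl)-5-(4-benzyloxy-3-bromo-5-methoxyphenyl)-4-[(tert-butyldimethylsilyloxy)methyl]oxolan-2-one (lactone A), via lithium enolate 15 (not isolated)
Conditions: LiHMDS, THF, −78 °C; 14, −78 to −40 °C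
Reagents that add atoms: none
Why: Lactone enolate alkylation, in which the benzylic bromide approaches the enolate face anti to the C3 silyloxymethyl group to give the 3,4-trans lactone, a C4 configuration that is only provisional because step 18 passes through the planar enolate again.

Step 9
Reactants: 3 (S)-4-benzyl-3-(4-methoxy-4-oxobutanoyl)oxazolidin-2-one; 17 4-(benzyloxy)-3-methoxybenzaldehyde
Product: 19 (S)-4-benzyl-3-{[(2S,3S)-2-(4-benzyloxy-3-methoxyphenyl)-5-oxooxolan-3-yl]carbonyl}oxazolidin-2-one (trans lactone imide B), via boron aldolate 18 (not isolated)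
Conditions: enolisation of 3 as in step 3 (Bu2BOTf, i-Pr2NEt, CH2Cl2, −78 to 0 °C); 17, −78 to 0 °C; pH 7 buffer, MeOH, 30% H2O2, 0 °C to rt
Reagents that add atoms: none
Why: The Evans syn aldol–lactonisation of step 3 is repeated with the boron enolate 6 described there, now adding to 17, so that C2 (S) and C3 (S) of unit B are set under auxiliary control and the 2,3-trans lactone closes by 5-exo-trig attack of the aldolate on the methyl ester.

Step 10
Reactants: 19 trans lactone imide B
Product: 21 (2S,3S)-2-(4-benzyloxy-3-methoxyphenyl)-5-oxooxolane-3-carboxylic acid, via peroxy acid 20 (not isolated)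
Conditions: LiOH, 30% H2O2, THF/H2O, 0 °C; Na2SO3; HCl to pH 2
Reagents that add atoms: hydrogen peroxide (as LiOOH), OO
Why: Hydroperoxide cleavage of the imide as in step 4 releases the acid and the auxiliary without touching the C2 and C3 configurations.

Step 11
Reactants: 21 (2S,3S)-2-(4-benzyloxy-3-methoxyphenyl)-5-oxooxolane-3-carboxylic acid
Product: 22 (4R,5S)-5-(4-benzyloxy-3-methoxyphenyl)-4-(hydroxymethyl)oxolan-2-one
Conditions: BH3·SMe2, THF, 0 °C to rt; MeOH
Reagents that add atoms: none
Why: Chemoselective borane reduction of the acid in the presence of the lactone, as in step 5.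

Step 12
Reactants: 22 (4R,5S)-5-(4-benzyloxy-3-methoxyphenyl)-4-(hydroxymethyl)oxolan-2-one
Product: 23 (4R,5S)-5-(4-benzyloxy-3-methoxyphenyl)-4-[(tert-butyldimethylsilyloxy)methyl]oxolan-2-one
Conditions: TBSCl, imidazole, DMF, 0 °C to rt
Reagents that add atoms: tert-butyldimethylsilyl chloride, CC(C)(C)[Si](C)(C)Cl
Why: Silylation of the primary C9 alcohol as in step 6.

Step 13
Reactants: 5 4-(benzyloxy)-3-bromo-5-methoxybenzaldehyde
Product: 24 (4-benzyloxy-3-bromo-5-methoxyphenyl)methanol
Conditions: NaBH4, MeOH/THF, 0 °C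
Reagents that add atoms: none
Why: Borohydride reduction of the aryl aldehyde is chemoselective and leaves the aryl bromide and the benzyl ether untouched.

Step 14
Reactants: 24 (4-benzyloxy-3-bromo-5-methoxyphenyl)methanol
Product: 25 2-(benzyloxy)-1-bromo-5-(bromomethyl)-3-methoxybenzene
Conditions: PBr3, CH2Cl2, 0 °C
Reagents that add atoms: phosphorus tribromide, BrP(Br)Br
Why: Benzylic bromination with PBr3 as in step 7, the aryl bromide being inert.

Step 15
Reactants: 23 (4R,5S)-5-(4-benzyloxy-3-methoxyphenyl)-4-[(tert-butyldimethylsilyloxy)methyl]oxolan-2-one; 25 2-(benzyloxy)-1-bromo-5-(bromomethyl)-3-methoxybenzene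
Product: 27 (3S,4R,5S)-3-(4-benzyloxy-3-bromo-5-methoxybenzyl)-5-(4-benzyloxy-3-methoxyphenyl)-4-[(tert-butyldimethylsilyloxy)methyl]oxolan-2-one (bromo lactone B), via lithium enolate 26 (not isolated)
Conditions: LiHMDS, THF, −78 °C; 25, −78 to −40 °C
Reagents that add atoms: none
Why: Lactone enolate alkylation anti to the C3 substituent as in step 8, the benzylic bromide reacting far faster than the aryl bromide.

Step 16
Reactants: 27 bromo lactone B
Product: 28 (3S,4R,5S)-3-[4-benzyloxy-3-methoxy-5-(4,4,5,5-tetramethyl-1,3,2-dioxaborolan-2-yl)benzyl]-5-(4-benzyloxy-3-methoxyphenyl)-4-[(tert-butyldimethylsilyloxy)methyl]oxolan-2-one (boronate B)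
Conditions: B2pin2, Pd(dppf)Cl2, KOAc, 1,4-dioxane, 85 °C
Reagents that add atoms: bis(pinacolato)diboron, CC1(C)OB(OC1(C)C)B1OC(C)(C)C(C)(C)O1
Why: Miyaura borylation with the weak base acetate converts the aryl bromide into the pinacol boronate without opening the lactone or cleaving the silyl ether.

Step 17
Reactants: 16 lactone A (aryl bromide on ring b); 28 boronate B (boronate on ring c)
Product: 29 all-trans bis(α-benzyl-γ-aryl-butyrolactone) with ring b of 16 bonded to ring c of 28 at the former C–Br and C–B carbons (two C9 OTBS groups; four aryl OBn groups)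
Conditions: SPhos Pd G3, K3PO4, toluene/H2O, 70 °C
Reagents that add atoms: none
Why: Suzuki–Miyaura coupling with a dialkylbiarylphosphine ligand is suited to joining two ortho-oxygenated rings, phosphate at moderate temperature should spare lactones and silyl ethers, and any C4 epimerisation would be irrelevant since C4 is re-set in step 18.

Step 18
Reactants: 29 all-trans bis-lactone
Product: 31 bis(α-hydroxy lactone) with each lactone (3S,4R,5S) and the new hydroxyl on target C4 trans to C9 (benzyl cis to C9), via dipotassium bis-enolate 30 (not isolated)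
Conditions: KHMDS (2.6 equiv), THF, −78 °C; (±)-3-phenyl-2-(phenylsulfonyl)oxaziridine (3 equiv), −78 °C; AcOH
Reagents that add atoms: 3-phenyl-2-(phenylsulfonyl)oxaziridine, O=S(=O)(c1ccccc1)N1OC1c1ccccc1
Why: KHMDS removes the C4 proton of each lactone to give the planar bis(potassium enolate) 30, and each enolate carbon attacks the electrophilic oxygen of the N-sulfonyloxaziridine with N–O cleavage, the adduct collapsing to the C4 alkoxide and the sulfonylimine, so that the two C4–O bonds are formed. The closest known reaction type is the oxaziridine α-hydroxylation of α-benzyl butyrolactone enolates used for α-hydroxy lactone lignans. No ring is closed in this step. Each new C4 stereocentre is controlled by the adjacent C3 silyloxymethyl group: oxygen enters the enolate face anti to the C3–C9 bond (syn to the more distant C2 aryl group), which places the C7' benzyl group cis to C9 and gives the (4S) carbinol of the target in both units. The step needs facial selectivity at both enolates and complete twofold conversion; the 1,2-relationship between C4 and the bulky C3 substituent should secure the first, while the separation of the two lactones at opposite ends of the biaryl, a small excess of base and oxidant, and potassium counter-ions (which disfavour enolate addition to the imine by-product) should secure the second.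

Step 19
Reactants: 31 bis(α-hydroxy lactone)
Product: 32 bis-lactol (both C5 carbonyls reduced to C5H–OH; anomeric mixture)
Conditions: DIBAL-H (excess), CH2Cl2, −78 °C; Rochelle salt
Reagents that add atoms: none
Why: DIBAL-H reduction of a lactone at −78 °C stops at the aluminium hemiacetal, the excess allowing for the two tertiary hydroxyls, and the new anomeric centres are removed in the next step.

Step 20
Reactants: 32 bis-lactol
Product: 33 bis-oxolane with each ring (2S,3R,4S), C5 as CH2, two C9 OTBS groups and four aryl OBn groups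
Conditions: Et3SiH, BF3·OEt2, CH2Cl2, −78 to −30 °C
Reagents that add atoms: none
Why: Ionic hydrogenation of a lactol, in which BF3 ionises the hemiacetal to the cyclic oxocarbenium ion that triethylsilane reduces to the C5 methylene, run cold so that the C2–O1 benzylic ether, the tertiary C4 hydroxyl and the TBS ethers are not ionised and no stereocentre is touched.

Step 21
Reactants: 33 bis-oxolane
Product: 34 tetra-O-benzyl ether of the target (both C9 hydroxyls free)
Conditions: TBAF, THF, 0 °C to rt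
Reagents that add atoms: none
Why: Fluoride desilylation frees the two primary alcohols while the phenols are still benzylated, so that no phenoxide and hence no quinone-methide epimerisation at C2 can arise.

Step 22
Reactants: 34 tetra-O-benzyl ether of the target
Product: 35 CNP0269573.1
Conditions: H2 (1 atm), 10% Pd/C, EtOAc/MeOH, rt
Reagents that add atoms: none
Why: Hydrogenolysis of the four aryl benzyl ethers over Pd/C under neutral conditions at 1 atm should be much faster than cleavage of the cyclic benzylic C2–O1 ether and delivers the target.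

**Compound list**

1 | (S)-4-benzyloxazolidin-2-one | O=C1N[C@@H](Cc2ccccc2)CO1 | starting material
2 | methyl 4-chloro-4-oxobutanoate | COC(=O)CCC(=O)Cl | starting material
3 | (S)-4-benzyl-3-(4-methoxy-4-oxobutanoyl)oxazolidin-2-one | COC(=O)CCC(=O)N1[C@@H](Cc2ccccc2)COC1=O | intermediate
4 | 5-bromovanillin (3-bromo-4-hydroxy-5-methoxybenzaldehyde) | COc1cc(C=O)cc(Br)c1O | starting material
5 | 4-(benzyloxy)-3-bromo-5-methoxybenzaldehyde | COc1cc(C=O)cc(Br)c1OCc1ccccc1 | intermediate
6 | (Z)-dibutylboron enolate of 3 (enolised at the imide α-carbon) | CCCCB(CCCC)O/C(=C\CC(=O)OC)N1[C@@H](Cc2ccccc2)COC1=O | intermediate (not isolated)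
7 | methyl (3S,4S)-4-(4-benzyloxy-3-bromo-5-methoxyphenyl)-3-[(S)-4-benzyl-2-oxooxazolidine-3-carbonyl]-4-[(dibutylboranyl)oxy]butanoate (syn boron aldolate A) | COC(=O)C[C@H](C(=O)N1[C@@H](Cc2ccccc2)COC1=O)[C@@H](c1cc(OC)c(OCc2ccccc2)c(Br)c1)OB(CCCC)CCCC | intermediate (not isolated)
8 | (S)-4-benzyl-3-{[(2S,3S)-2-(4-benzyloxy-3-bromo-5-methoxyphenyl)-5-oxooxolan-3-yl]carbonyl}oxazolidin-2-one | O=C1O[C@H](c2cc(OC)c(OCc3ccccc3)c(Br)c2)[C@@H](C(=O)N2[C@@H](Cc3ccccc3)COC2=O)C1 | intermediate
9 | (2S,3S)-2-(4-benzyloxy-3-bromo-5-methoxyphenyl)-5-oxooxolane-3-carboperoxoic acid | O=C1O[C@H](c2cc(OC)c(OCc3ccccc3)c(Br)c2)[C@@H](C(=O)OO)C1 | intermediate (not isolated)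
10 | (2S,3S)-2-(4-benzyloxy-3-bromo-5-methoxyphenyl)-5-oxooxolane-3-carboxylic acid | O=C1O[C@H](c2cc(OC)c(OCc3ccccc3)c(Br)c2)[C@@H](C(=O)O)C1 | intermediate
11 | (4R,5S)-5-(4-benzyloxy-3-bromo-5-methoxyphenyl)-4-(hydroxymethyl)oxolan-2-one | O=C1O[C@H](c2cc(OC)c(OCc3ccccc3)c(Br)c2)[C@@H](CO)C1 | intermediate
12 | (4R,5S)-5-(4-benzyloxy-3-bromo-5-methoxyphenyl)-4-[(tert-butyldimethylsilyloxy)methyl]oxolan-2-one | O=C1O[C@H](c2cc(OC)c(OCc3ccccc3)c(Br)c2)[C@@H](CO[Si](C)(C)C(C)(C)C)C1 | intermediate
13 | (4-benzyloxy-3-methoxyphenyl)methanol | COc1cc(CO)ccc1OCc1ccccc1 | starting material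
14 | 1-(benzyloxy)-4-(bromomethyl)-2-methoxybenzene | COc1cc(CBr)ccc1OCc1ccccc1 | intermediate
15 | lithium enolate of 12 | [Li]OC1=C[C@H](CO[Si](C)(C)C(C)(C)C)[C@@H](c2cc(OC)c(OCc3ccccc3)c(Br)c2)O1 | intermediate (not isolated)
16 | (3S,4R,5S)-3-(4-benzyloxy-3-methoxybenzyl)-5-(4-benzyloxy-3-bromo-5-methoxyphenyl)-4-[(tert-butyldimethylsilyloxy)methyl]oxolan-2-one | O=C1O[C@H](c2cc(OC)c(OCc3ccccc3)c(Br)c2)[C@@H](CO[Si](C)(C)C(C)(C)C)[C@@H]1Cc1ccc(OCc2ccccc2)c(OC)c1 | intermediate
17 | 4-(benzyloxy)-3-methoxybenzaldehyde | COc1cc(C=O)ccc1OCc1ccccc1 | starting material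
18 | methyl (3S,4S)-4-(4-benzyloxy-3-methoxyphenyl)-3-[(S)-4-benzyl-2-oxooxazolidine-3-carbonyl]-4-[(dibutylboranyl)oxy]butanoate (syn boron aldolate B) | COC(=O)C[C@H](C(=O)N1[C@@H](Cc2ccccc2)COC1=O)[C@@H](c1ccc(OCc2ccccc2)c(OC)c1)OB(CCCC)CCCC | intermediate (not isolated)
19 | (S)-4-benzyl-3-{[(2S,3S)-2-(4-benzyloxy-3-methoxyphenyl)-5-oxooxolan-3-yl]carbonyl}oxazolidin-2-one | O=C1O[C@H](c2ccc(OCc3ccccc3)c(OC)c2)[C@@H](C(=O)N2[C@@H](Cc3ccccc3)COC2=O)C1 | intermediate
20 | (2S,3S)-2-(4-benzyloxy-3-methoxyphenyl)-5-oxooxolane-3-carboperoxoic acid | O=C1O[C@H](c2ccc(OCc3ccccc3)c(OC)c2)[C@@H](C(=O)OO)C1 | intermediate (not isolated)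
21 | (2S,3S)-2-(4-benzyloxy-3-methoxyphenyl)-5-oxooxolane-3-carboxylic acid | O=C1O[C@H](c2ccc(OCc3ccccc3)c(OC)c2)[C@@H](C(=O)O)C1 | intermediate
22 | (4R,5S)-5-(4-benzyloxy-3-methoxyphenyl)-4-(hydroxymethyl)oxolan-2-one | O=C1O[C@H](c2ccc(OCc3ccccc3)c(OC)c2)[C@@H](CO)C1 | intermediate
23 | (4R,5S)-5-(4-benzyloxy-3-methoxyphenyl)-4-[(tert-butyldimethylsilyloxy)methyl]oxolan-2-one | O=C1O[C@H](c2ccc(OCc3ccccc3)c(OC)c2)[C@@H](CO[Si](C)(C)C(C)(C)C)C1 | intermediate
24 | (4-benzyloxy-3-bromo-5-methoxyphenyl)methanol | COc1cc(CO)cc(Br)c1OCc1ccccc1 | intermediate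
25 | 2-(benzyloxy)-1-bromo-5-(bromomethyl)-3-methoxybenzene | COc1cc(CBr)cc(Br)c1OCc1ccccc1 | intermediate
26 | lithium enolate of 23 | [Li]OC1=C[C@H](CO[Si](C)(C)C(C)(C)C)[C@@H](c2ccc(OCc3ccccc3)c(OC)c2)O1 | intermediate (not isolated)
27 | (3S,4R,5S)-3-(4-benzyloxy-3-bromo-5-methoxybenzyl)-5-(4-benzyloxy-3-methoxyphenyl)-4-[(tert-butyldimethylsilyloxy)methyl]oxolan-2-one | O=C1O[C@H](c2ccc(OCc3ccccc3)c(OC)c2)[C@@H](CO[Si](C)(C)C(C)(C)C)[C@@H]1Cc1cc(OC)c(OCc2ccccc2)c(Br)c1 | intermediate
28 | (3S,4R,5S)-3-[4-benzyloxy-3-methoxy-5-(4,4,5,5-tetramethyl-1,3,2-dioxaborolan-2-yl)benzyl]-5-(4-benzyloxy-3-methoxyphenyl)-4-[(tert-butyldimethylsilyloxy)methyl]oxolan-2-one | O=C1O[C@H](c2ccc(OCc3ccccc3)c(OC)c2)[C@@H](CO[Si](C)(C)C(C)(C)C)[C@@H]1Cc1cc(OC)c(OCc2ccccc2)c(B2OC(C)(C)C(C)(C)O2)c1 | intermediate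
29 | (3S,4R,5S)-3-(4-benzyloxy-3-methoxybenzyl)-5-{4-benzyloxy-3-[2-benzyloxy-3-methoxy-5-({(3S,4R,5S)-5-(4-benzyloxy-3-methoxyphenyl)-4-[(tert-butyldimethylsilyloxy)methyl]-2-oxooxolan-3-yl}methyl)phenyl]-5-methoxyphenyl}-4-[(tert-butyldimethylsilyloxy)methyl]oxolan-2-one (all-trans bis-lactone) | COc1cc(C[C@@H]2C(=O)O[C@H](c3cc(OC)c(OCc7ccccc7)c(-c4cc(C[C@@H]5C(=O)O[C@H](c6ccc(OCc7ccccc7)c(OC)c6)[C@H]5CO[Si](C)(C)C(C)(C)C)cc(OC)c4OCc7ccccc7)c3)[C@H]2CO[Si](C)(C)C(C)(C)C)ccc1OCc7ccccc7 | intermediate
30 | dipotassium bis-enolate of 29 (both C4=C5–OK) | COc1cc(CC2=C(O[K])O[C@H](c3cc(OC)c(OCc7ccccc7)c(-c4cc(CC5=C(O[K])O[C@H](c6ccc(OCc7ccccc7)c(OC)c6)[C@H]5CO[Si](C)(C)C(C)(C)C)cc(OC)c4OCc7ccccc7)c3)[C@H]2CO[Si](C)(C)C(C)(C)C)ccc1OCc7ccccc7 | intermediate (not isolated)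
31 | bis(α-hydroxy lactone): compound 29 with a hydroxyl on C3 of each oxolan-2-one, each lactone (3S,4R,5S), OH trans and benzyl cis to the CH2OTBS group | COc1cc(C[C@@]2(O)C(=O)O[C@H](c3cc(OC)c(OCc7ccccc7)c(-c4cc(C[C@@]5(O)C(=O)O[C@H](c6ccc(OCc7ccccc7)c(OC)c6)[C@H]5CO[Si](C)(C)C(C)(C)C)cc(OC)c4OCc7ccccc7)c3)[C@H]2CO[Si](C)(C)C(C)(C)C)ccc1OCc7ccccc7 | intermediate
32 | bis-lactol: compound 31 with both lactone carbonyls reduced to CH–OH (anomeric mixture) | COc1cc(C[C@@]2(O)C(O)O[C@H](c3cc(OC)c(OCc7ccccc7)c(-c4cc(C[C@@]5(O)C(O)O[C@H](c6ccc(OCc7ccccc7)c(OC)c6)[C@H]5CO[Si](C)(C)C(C)(C)C)cc(OC)c4OCc7ccccc7)c3)[C@H]2CO[Si](C)(C)C(C)(C)C)ccc1OCc7ccccc7 | intermediate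
33 | bis-oxolane: target skeleton with each ring (2S,3R,4S), both C9 hydroxyls as TBS ethers and all four phenols as benzyl ethers | COc1cc(C[C@@]2(O)CO[C@H](c3cc(OC)c(OCc7ccccc7)c(-c4cc(C[C@@]5(O)CO[C@H](c6ccc(OCc7ccccc7)c(OC)c6)[C@H]5CO[Si](C)(C)C(C)(C)C)cc(OC)c4OCc7ccccc7)c3)[C@H]2CO[Si](C)(C)C(C)(C)C)ccc1OCc7ccccc7 | intermediate
34 | tetra-O-benzyl ether of the target (four phenols benzylated, all alcohols free) | COc1cc(C[C@@]2(O)CO[C@H](c3cc(OC)c(OCc7ccccc7)c(-c4cc(C[C@@]5(O)CO[C@H](c6ccc(OCc7ccccc7)c(OC)c6)[C@H]5CO)cc(OC)c4OCc7ccccc7)c3)[C@H]2CO)ccc1OCc7ccccc7 | intermediate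
35 | CNP0269573.1: 5,5'-linked bis-olivil-type dilignan, each oxolane (2S,3R,4S) | COc1cc(C[C@@]2(O)CO[C@H](c3cc(OC)c(O)c(-c4cc(C[C@@]5(O)CO[C@H](c6ccc(O)c(OC)c6)[C@H]5CO)cc(OC)c4O)c3)[C@H]2CO)ccc1O | target

**Step count and risks**

Total steps: 22. Longest linear sequence: 13 steps (1, 9, 10, 11, 12, 15, 16, 17, 18, 19, 20, 21, 22).

The three steps most likely to fail:

The twofold hydroxylation (step 18). What may go wrong: incomplete enolisation of one of the two hindered tertiary C4–H positions; addition of an enolate to the sulfonylimine by-product; or erosion of facial selectivity because the C2 aryl group sits on the face that the oxidant must use. Fallback: setting out from 29, the bis-enolate is trapped with TMSCl (KHMDS, THF, −78 °C) as the bis(trimethylsilyl ketene acetal) F1. This neutral, non-aggregated species is then epoxidised with dimethyldioxirane in acetone/CH2Cl2 at low temperature (Rubottom-type oxidation, again anti to the C3 substituent). Silyl migration should give the bis(α-trimethylsilyloxy lactone) F2. Citric acid in methanol then removes the tertiary TMS ethers in the presence of the primary TBS ethers, and the route is rejoined at 31.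

The lactol deoxygenation (step 20). What may go wrong: the Lewis acid ionises the electron-rich benzylic C2–O1 bond, leading to epimerisation at C2 or reductive ring opening; or the α-hydroxy oxocarbenium ion undergoes a 1,2-shift before it is reduced. Fallback: setting out from 31, LiBH4 in THF reduces both lactones to the bis-triol F3 (in each unit a benzylic C2–OH, the tertiary C4–OH and a primary C5–OH). Catalytic camphorsulfonic acid in CH2Cl2 then closes both oxolanes by attack of the C5 hydroxyl on the C2 benzylic cation. The oxetane that the C4 hydroxyl could form is strongly disfavoured. This acid-mediated etherification of 7-aryl lignan polyols is expected to place the aryl group trans to the C3 substituent, as the target requires, and the route is rejoined at 33.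

The biaryl coupling (step 17). What may go wrong: protodeboronation of the electron-rich ortho-benzyloxy boronate; slow transmetalation between two ortho-oxygenated partners; or opening of the lactones by aqueous phosphate. Fallback: setting out from 27, palladium-catalysed stannylation with hexamethylditin (Pd(PPh3)4, toluene, 100 °C) gives the aryltrimethylstannane F4. This is coupled with bromide 16 under base-free and water-free Stille conditions (Pd(PPh3)4, CuI, DMF, 80 °C), and the route is rejoined at 29.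

**Further compounds**

F1 | step 18 | bis(trimethylsilyl ketene acetal) of 29 (both C4=C5–OSiMe3) | COc1cc(CC2=C(O[Si](C)(C)C)O[C@H](c3cc(OC)c(OCc7ccccc7)c(-c4cc(CC5=C(O[Si](C)(C)C)O[C@H](c6ccc(OCc7ccccc7)c(OC)c6)[C@H]5CO[Si](C)(C)C(C)(C)C)cc(OC)c4OCc7ccccc7)c3)[C@H]2CO[Si](C)(C)C(C)(C)C)ccc1OCc7ccccc7
F2 | step 18 | bis(α-trimethylsilyloxy lactone): compound 31 with both tertiary hydroxyls as TMS ethers | COc1cc(C[C@@]2(O[Si](C)(C)C)C(=O)O[C@H](c3cc(OC)c(OCc7ccccc7)c(-c4cc(C[C@@]5(O[Si](C)(C)C)C(=O)O[C@H](c6ccc(OCc7ccccc7)c(OC)c6)[C@H]5CO[Si](C)(C)C(C)(C)C)cc(OC)c4OCc7ccccc7)c3)[C@H]2CO[Si](C)(C)C(C)(C)C)ccc1OCc7ccccc7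
F3 | step 20 | bis-triol from reduction of both lactones of 31 (each unit: benzylic C2–OH, tertiary C4–OH, primary C5–OH, C9 OTBS) | COc1cc(C[C@@](O)(CO)[C@H](CO[Si](C)(C)C(C)(C)C)[C@H](O)c2cc(OC)c(OCc7ccccc7)c(-c3cc(C[C@@](O)(CO)[C@H](CO[Si](C)(C)C(C)(C)C)[C@H](O)c4ccc(OCc7ccccc7)c(OC)c4)cc(OC)c3OCc7ccccc7)c2)ccc1OCc7ccccc7
F4 | step 17 | (3S,4R,5S)-3-[4-benzyloxy-3-methoxy-5-(trimethylstannyl)benzyl]-5-(4-benzyloxy-3-methoxyphenyl)-4-[(tert-butyldimethylsilyloxy)methyl]oxolan-2-one | O=C1O[C@H](c2ccc(OCc3ccccc3)c(OC)c2)[C@@H](CO[Si](C)(C)C(C)(C)C)[C@@H]1Cc1cc(OC)c(OCc2ccccc2)c([Sn](C)(C)C)c1
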